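The constants are those of an exercise; the result is computed.

Which holds more of the first end groups when the time is up, links or rings, and how large is the leader's share?

common to all: first end groups 0.050 M; gas 11 mM (held); time 1.5 min
- Saturday's: temperature 60 °C
- Wednesday's: temperature 80 °C

* which of these there is most of at the end, counted by the first end groups in it, Saturday's (first end groups / rings / links)
* which of these there is most of at the end, counted by the first end groups in it, Wednesday's (first end groups / rings / links)
* final amount of the leader among these, as a percentage of the first end groups charged, in Saturday's
* final amount of the leader among these, as a percentage of the first end groups charged, in Wednesday's

- at the start none of second end groups is dissolved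
- the constants hold at 60 °C; other temperatures follow from the activation energies

    gas ⇌ second end groups, rate k1*(csat - [second end groups]) (k1 = 0.28 /s, csat = 11 mM)
    second end groups → decomposed reagent (k2 = 0.071 /s, Ea2 = 79.0 kJ/mol)
    first end groups + second end groups → links (k3 = 11 /M/s, Ea3 = 56.0 kJ/mol)
    first end groups + second end groups → rings, rate k4*[first end groups] as long as [second end groups] is above zero (k4 = 0.0053 /s, Ea4 = 97.0 kJ/mol)
    (constants at 60 °C)

A first end group leaves by one of two roads, and each road also takes up one second end group. The pace of the link road follows the dissolved second end groups; the pace of the ring road does not, as long as some are dissolved. At the charge on Saturday's, link formation by itself gives second end groups a half-life of 1.3 s, much shorter than the run, so they are reckoned here at a steady level (a resting state), fed by the gas as fast as they are consumed.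

Set the demand of the ring road at the full charge against the fastest feed the gas can give. That ratio is the ring load, reckoned as 0.0860 for Saturday's and 0.625 for Wednesday's, with its constants taken to its temperature. A second number, the end ratio, is the ring pace over the link pace at the level second end groups hold once first end groups are gone: 0.0549 for Saturday's and 0.230 for Wednesday's.

Solving the steady level gives the link share of the groups leaving, with a fraction f of the charge left, as one minus load times f, over one plus end ratio. This is a straight line in f, so integrating down to an empty charge puts half the load in the numerator. The ring load by itself would give links 95.7% and 68.8%, so one number is not enough, and the end ratio has to lower both. With both numbers, and the charge taken as used up in time, Saturday's ends with links ahead at 90.7%, and Wednesday's with links ahead at 55.9%.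

The forecast gives links at 90.4% for Saturday's and links at 55.7% for Wednesday's, with “links still stay narrowly ahead”.

The simulation gives links at 89.9% for Saturday's, with rings at 10.1%, and links at 54.2% for Wednesday's, with rings at 45.8%.

On Wednesday's at 0.636 min, second end groups have a half-life of 1.9 s by decomposition against 0.90 min by links, far shorter. They are made 1.02 times as fast as they are used up, so the steady level reckoned with stood in that flask. The neighbour of Wednesday's charged with 0.20 M has a ring load of 2.50, above one, so the reckoned link share stands at zero until the charge is down to the fraction one over the load, where the straight line crosses zero. Links then come from that last fraction, which gives 16.3%. That flask ends with links at 16.1% and rings at 83.8%.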